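**Strategy.** The γ-lactone ring of the 6-oxabicyclo[3.2.1]octan-7-one core (O6–C5–C8–C1–C7) is treated as a ring-expanded cyclobutanone. The carbons C7, C1, C8 and C5 are first joined as a bicyclo[3.1.1]heptan-6-one; Baeyer–Villiger oxidation then inserts O6 next to the isopropenyl-bearing C5. The key step is an intramolecular [2+2] cycloaddition of an isopropenylketene with the near double bond of a tethered (E)-1,3-diene. It forms C7–C1 and C5–C8, both carbocyclic rings and three stereocentres in one operation. Its precursor is an acyclic dienoic acid chloride built from (R)-citronellal, in which ene chemistry turns the isopropylidene end into the ketene unit.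

Key step: step 6

Remark: (R)-citronellal of high enantiomeric purity is assumed. Compounds 6, 8, 9 and 10 are epimer mixtures at the carbon that becomes the ketene α-carbon (drawn without configuration); both epimers converge in step 6. Cyclobutanone 12 is a cis-2,3-dialkenylcyclobutanone and is therefore made at low temperature and oxidised without delay.

Step 1
Reactants: 1 (R)-citronellal, (3R)-3,7-dimethyloct-6-enal
Product: 2 (3R)-3,7-dimethyloct-6-en-1-yne
Conditions: C4F9SO2F, P2-Et phosphazene base EtN=P(NMe2)2–N=P(NMe2)3, DMF, 0 → 25 °C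
Reagents that add atoms: none
Why: One-pot enol nonaflate formation and base-induced β-elimination (aldehyde-to-alkyne dehydration via an alkenyl sulfonate) should give the terminal alkyne without homologation; the stereocentre is not an enolisable position and is retained.

Step 2
Reactants: 2 (3R)-3,7-dimethyloct-6-en-1-yne; 3 tert-butyl(2-iodoethoxy)dimethylsilane
Product: 4 2-[(1E,3R)-2-{2-[(tert-butyldimethylsilyl)oxy]ethyl}-3,7-dimethylocta-1,6-dien-1-yl]-4,4,5,5-tetramethyl-1,3,2-dioxaborolane
Conditions: B2pin2, CuCl (10 mol%), Xantphos, NaOtBu, THF, 25 °C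
Reagents that add atoms: bis(pinacolato)diboron, CC1(C)OB(OC1(C)C)B1OC(C)(C)C(C)(C)O1
Why: Copper-catalysed alkylboration of a terminal alkyne (syn borylcupration with boron at the terminal carbon, then alkylation of the alkenylcopper with retention) should place the new alkyl group cis to boron and so fix the (E) geometry of the trisubstituted alkene.

Step 3
Reactants: 4 the alkenyl boronate; 5 formaldehyde (used as paraformaldehyde)
Product: 6 (2RS,5R,6E)-6-{2-[(tert-butyldimethylsilyl)oxy]ethyl}-5-methyl-2-(prop-1-en-2-yl)-7-(4,4,5,5-tetramethyl-1,3,2-dioxaborolan-2-yl)hept-6-en-1-ol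
Conditions: Me2AlCl, CH2Cl2, −78 → 0 °C
Reagents that add atoms: none
Why: The Me2AlCl-promoted carbonyl-ene reaction should attack the electron-rich isopropylidene group at its less substituted carbon with hydrogen transfer from a methyl group, which creates the isopropenyl group and the future ketene carbon at once; the alkenyl boronate is too electron-poor to compete and the new stereocentre forms unselectively (it is erased in step 6).

Step 4
Reactants: 6 the boronate alcohol; 7 vinyl bromide
Product: 8 (2RS,5R,6E)-6-{2-[(tert-butyldimethylsilyl)oxy]ethyl}-5-methyl-2-(prop-1-en-2-yl)nona-6,8-dien-1-ol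
Conditions: Pd(PPh3)4 (5 mol%), 2 M aq. NaOH, THF, 60 °C, sealed tube
Reagents that add atoms: none
Why: Suzuki–Miyaura coupling of the alkenyl boronate should proceed with retention of alkene geometry and gives the (E)-1,3-diene that steers the cycloaddition.

Step 5
Reactants: 8 the dienol
Product: 9 (2RS,5R,6E)-6-{2-[(tert-butyldimethylsilyl)oxy]ethyl}-5-methyl-2-(prop-1-en-2-yl)nona-6,8-dienoic acid
Conditions: TEMPO (10 mol%), PhI(OAc)2, MeCN/pH 7 phosphate buffer, 25 °C
Reagents that add atoms: water, O
Why: Oxoammonium-mediated oxidation should take the primary alcohol through the aldehyde hydrate to the carboxylic acid without touching the diene, the silyl ether or the C5 stereocentre.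

Step 6
Reactants: 9 the dienoic acid
Product: 12 (1R,2R,5S,7R)-1-{2-[(tert-butyldimethylsilyl)oxy]ethyl}-7-ethenyl-2-methyl-5-(prop-1-en-2-yl)bicyclo[3.1.1]heptan-6-one, via acid chloride 10 (not isolated), via vinylketene 11 (not isolated)
Conditions: 1-chloro-N,N,2-trimethylprop-1-en-1-amine, CH2Cl2, 0 → 25 °C; then slow addition to Et3N, CH2Cl2, 40 °C (0.005 M)
Reagents that add atoms: none
Why: The chloroenamine converts 9 into acid chloride 10, which Et3N dehydrochlorinates at the doubly activated α-position to isopropenylketene 11; this adds across the 6,7-double bond of 11 (the diene end that carries the tether) in a concerted, asynchronous [π2s+π2a] cycloaddition. The reaction type is the intramolecular ketene–alkene [2+2] cycloaddition that gives bicyclo[3.1.1]heptan-6-ones, combined with the general orientation of ketene–1,3-diene additions that gives 3-vinylcyclobutanones. The cyclobutanone closes by [2+2] and the cyclohexane ring closes with it in the bridged mode, because the three-carbon tether joins the ketene α-carbon to the diene terminus while the new bond from that α-carbon goes to the neighbouring internal diene carbon. Suprafacial addition to the (E)-alkene fixes the relative configuration of C1, C5 and C7 of 12 and places the vinyl group, which is trans to the tether on the alkene, on the outer face away from the three-carbon bridge; the existing C2 stereocentre should steer the face by keeping its methyl group equatorial on the chair-like six-membered ring that contains the vinyl-bearing bridge. The step needs the bridged and not the fused orientation: the ketene carbonyl carbon should bond to the diene terminus so that charge develops as an allyl cation, the fused alternative would have to join two fully substituted carbons, and the (E) geometry makes the distal double bond unreachable. Both epimers of 9 give the same ketene.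

Step 7
Reactants: 12 the cyclobutanone
Product: 13 (1R,2R,5S,8R)-1-{2-[(tert-butyldimethylsilyl)oxy]ethyl}-8-ethenyl-2-methyl-5-(prop-1-en-2-yl)-6-oxabicyclo[3.2.1]octan-7-one
Conditions: 30% aq. H2O2, CF3CH2OH, 0 → 25 °C
Reagents that add atoms: hydrogen peroxide, OO
Why: Baeyer–Villiger oxidation of the strained cyclobutanone should occur with migration of the bridgehead that carries the isopropenyl group (tertiary and allylic, the better migrating group) and with retention of its configuration, which inserts the ring oxygen between the carbonyl carbon and that carbon; H2O2 in CF3CH2OH should leave the unactivated alkenes alone.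

Step 8
Reactants: 13 the vinyl lactone; 14 methyl acrylate
Product: 15 methyl (2E)-3-[(1R,2R,5S,8R)-1-{2-[(tert-butyldimethylsilyl)oxy]ethyl}-2-methyl-7-oxo-5-(prop-1-en-2-yl)-6-oxabicyclo[3.2.1]octan-8-yl]prop-2-enoate
Conditions: second-generation Hoveyda–Grubbs catalyst RuCl2(H2IMes)(=CH–C6H4-2-OiPr) (5 mol%), toluene, 60 °C
Reagents that add atoms: none
Why: Olefin cross-metathesis of the monosubstituted vinyl group with excess acrylate should give the (E)-enoate, while the hindered 1,1-disubstituted isopropenyl group should stay out of the metathesis.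

Step 9
Reactants: 15 the enoate
Product: 16 methyl 3-[(1R,2R,5S,8R)-1-{2-[(tert-butyldimethylsilyl)oxy]ethyl}-2-methyl-7-oxo-5-(prop-1-en-2-yl)-6-oxabicyclo[3.2.1]octan-8-yl]propanoate
Conditions: Cu(OAc)2 (5 mol%), 1,2-bis(diphenylphosphino)benzene (5 mol%), (EtO)2MeSiH, t-BuOH, toluene, 25 °C
Reagents that add atoms: none
Why: Copper hydride conjugate reduction should reduce only the enoate C=C bond; the lactone, the isolated isopropenyl group and the silyl ether are not substrates.

Step 10
Reactants: 16 the silyl ether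
Product: 17 methyl 3-[(1R,2R,5S,8R)-1-(2-hydroxyethyl)-2-methyl-7-oxo-5-(prop-1-en-2-yl)-6-oxabicyclo[3.2.1]octan-8-yl]propanoate
Conditions: Bu4NF, AcOH, THF, 0 → 25 °C
Reagents that add atoms: none
Why: Fluoride-mediated desilylation buffered with AcOH should free the primary alcohol without opening the lactone or touching the methyl ester.

Step 11
Reactants: 17 the alcohol
Product: 18 methyl 3-[(1R,2R,5S,8R)-1-(2-iodoethyl)-2-methyl-7-oxo-5-(prop-1-en-2-yl)-6-oxabicyclo[3.2.1]octan-8-yl]propanoate
Conditions: I2, PPh3, imidazole, CH2Cl2, 0 °C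
Reagents that add atoms: iodine, II
Why: Appel-type iodination should convert the unhindered primary alcohol into the iodide by SN2 displacement of the alkoxyphosphonium group.

Step 12
Reactants: 18 the iodide; 19 3-bromofuran-2(5H)-one
Product: 21 methyl 3-[(1R,2R,5S,8R)-2-methyl-7-oxo-1-[2-(2-oxo-2,5-dihydrofuran-3-yl)ethyl]-5-(prop-1-en-2-yl)-6-oxabicyclo[3.2.1]octan-8-yl]propanoate, via alkylzinc iodide 20 (not isolated)
Conditions: Zn dust, LiCl, THF, 40 °C; then 19, Pd2(dba)3 (2.5 mol%), SPhos (10 mol%), THF, 25 °C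
Reagents that add atoms: none
Why: Zinc insertion into the primary C–I bond gives an alkylzinc iodide that tolerates the ester and the lactone, and base-free Negishi coupling with the alkenyl bromide should join the sp3 and sp2 carbons without isomerising the base-sensitive butenolide.

**Compound list**

1 | (R)-citronellal, (3R)-3,7-dimethyloct-6-enal | O=CC[C@H](C)CCC=C(C)C | starting material
2 | (3R)-3,7-dimethyloct-6-en-1-yne | C#C[C@H](C)CCC=C(C)C | intermediate
3 | tert-butyl(2-iodoethoxy)dimethylsilane | CC(C)(C)[Si](C)(C)OCCI | starting material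
4 | 2-[(1E,3R)-2-{2-[(tert-butyldimethylsilyl)oxy]ethyl}-3,7-dimethylocta-1,6-dien-1-yl]-4,4,5,5-tetramethyl-1,3,2-dioxaborolane | CC(C)=CCC[C@@H](C)/C(CCO[Si](C)(C)C(C)(C)C)=C/B1OC(C)(C)C(C)(C)O1 | intermediate
5 | formaldehyde (as paraformaldehyde) | C=O | starting material
6 | (2RS,5R,6E)-6-{2-[(tert-butyldimethylsilyl)oxy]ethyl}-5-methyl-2-(prop-1-en-2-yl)-7-(4,4,5,5-tetramethyl-1,3,2-dioxaborolan-2-yl)hept-6-en-1-ol | C=C(C)C(CO)CC[C@@H](C)/C(CCO[Si](C)(C)C(C)(C)C)=C/B1OC(C)(C)C(C)(C)O1 | intermediate
7 | vinyl bromide | C=CBr | starting material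
8 | (2RS,5R,6E)-6-{2-[(tert-butyldimethylsilyl)oxy]ethyl}-5-methyl-2-(prop-1-en-2-yl)nona-6,8-dien-1-ol | C=C(C)C(CO)CC[C@@H](C)/C(CCO[Si](C)(C)C(C)(C)C)=C/C=C | intermediate
9 | (2RS,5R,6E)-6-{2-[(tert-butyldimethylsilyl)oxy]ethyl}-5-methyl-2-(prop-1-en-2-yl)nona-6,8-dienoic acid | C=C(C)C(C(=O)O)CC[C@@H](C)/C(CCO[Si](C)(C)C(C)(C)C)=C/C=C | intermediate
10 | (2RS,5R,6E)-6-{2-[(tert-butyldimethylsilyl)oxy]ethyl}-5-methyl-2-(prop-1-en-2-yl)nona-6,8-dienoyl chloride | C=C(C)C(C(=O)Cl)CC[C@@H](C)/C(CCO[Si](C)(C)C(C)(C)C)=C/C=C | intermediate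
11 | (5R,6E)-6-{2-[(tert-butyldimethylsilyl)oxy]ethyl}-5-methyl-2-(prop-1-en-2-yl)nona-1,6,8-trien-1-one (vinylketene) | C=C(C)C(=C=O)CC[C@@H](C)/C(CCO[Si](C)(C)C(C)(C)C)=C/C=C | intermediate
12 | (1R,2R,5S,7R)-1-{2-[(tert-butyldimethylsilyl)oxy]ethyl}-7-ethenyl-2-methyl-5-(prop-1-en-2-yl)bicyclo[3.1.1]heptan-6-one | C=C(C)[C@@]12CC[C@@H](C)[C@@](CCO[Si](C)(C)C(C)(C)C)(C1=O)[C@H]2C=C | intermediate
13 | (1R,2R,5S,8R)-1-{2-[(tert-butyldimethylsilyl)oxy]ethyl}-8-ethenyl-2-methyl-5-(prop-1-en-2-yl)-6-oxabicyclo[3.2.1]octan-7-one | C=C(C)[C@@]12CC[C@@H](C)[C@@](CCO[Si](C)(C)C(C)(C)C)(C(=O)O1)[C@H]2C=C | intermediate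
14 | methyl acrylate | C=CC(=O)OC | starting material
15 | methyl (2E)-3-[(1R,2R,5S,8R)-1-{2-[(tert-butyldimethylsilyl)oxy]ethyl}-2-methyl-7-oxo-5-(prop-1-en-2-yl)-6-oxabicyclo[3.2.1]octan-8-yl]prop-2-enoate | C=C(C)[C@@]12CC[C@@H](C)[C@@](CCO[Si](C)(C)C(C)(C)C)(C(=O)O1)[C@H]2/C=C/C(=O)OC | intermediate
16 | methyl 3-[(1R,2R,5S,8R)-1-{2-[(tert-butyldimethylsilyl)oxy]ethyl}-2-methyl-7-oxo-5-(prop-1-en-2-yl)-6-oxabicyclo[3.2.1]octan-8-yl]propanoate | C=C(C)[C@@]12CC[C@@H](C)[C@@](CCO[Si](C)(C)C(C)(C)C)(C(=O)O1)[C@H]2CCC(=O)OC | intermediate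
17 | methyl 3-[(1R,2R,5S,8R)-1-(2-hydroxyethyl)-2-methyl-7-oxo-5-(prop-1-en-2-yl)-6-oxabicyclo[3.2.1]octan-8-yl]propanoate | C=C(C)[C@@]12CC[C@@H](C)[C@@](CCO)(C(=O)O1)[C@H]2CCC(=O)OC | intermediate
18 | methyl 3-[(1R,2R,5S,8R)-1-(2-iodoethyl)-2-methyl-7-oxo-5-(prop-1-en-2-yl)-6-oxabicyclo[3.2.1]octan-8-yl]propanoate | C=C(C)[C@@]12CC[C@@H](C)[C@@](CCI)(C(=O)O1)[C@H]2CCC(=O)OC | intermediate
19 | 3-bromofuran-2(5H)-one | O=C1OCC=C1Br | starting material
20 | iodo{2-[(1R,2R,5S,8R)-8-(3-methoxy-3-oxopropyl)-2-methyl-7-oxo-5-(prop-1-en-2-yl)-6-oxabicyclo[3.2.1]octan-1-yl]ethyl}zinc | C=C(C)[C@@]12CC[C@@H](C)[C@@](CC[Zn]I)(C(=O)O1)[C@H]2CCC(=O)OC | intermediate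
21 | methyl 3-[(1R,2R,5S,8R)-2-methyl-7-oxo-1-[2-(2-oxo-2,5-dihydrofuran-3-yl)ethyl]-5-(prop-1-en-2-yl)-6-oxabicyclo[3.2.1]octan-8-yl]propanoate | C=C(C)[C@@]12CC[C@@H](C)[C@@](CCC3=CCOC3=O)(C(=O)O1)[C@H]2CCC(=O)OC | target

Total step count: 12. Longest linear sequence: 12 steps (1 → 21).

**Steps most likely to fail**

1. Step 6. Three processes may compete with the wanted cycloaddition: closure in the fused orientation (ketene carbonyl carbon to the internal alkene carbon), ketene dimerisation before the hindered ring closure, and [3,3]-sigmatropic ring expansion of the cis-dialkenylcyclobutanone if the mixture is heated; facial selectivity with respect to the methyl-bearing stereocentre may also be modest. Fallback (keteniminium cycloaddition, a more electrophilic and more strongly charge-controlled partner that reacts at lower temperature): from acid 9, amide coupling with pyrrolidine (EDC·HCl, HOBt, CH2Cl2) would give the pyrrolidine amide F1. Tf2O and 2,6-di-tert-butyl-4-methylpyridine in ClCH2CH2Cl (0 → 40 °C) would generate the keteniminium ion, whose [2+2] cycloaddition with the same diene double bond would give the cyclobutaniminium triflate F2. Hydrolysis of F2 with aqueous NaHCO3 rejoins the route at cyclobutanone 12.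

2. Step 2. The β-silyloxy alkyl iodide may undergo base-induced elimination, and the alkenylcopper may be protonated instead of alkylated (net hydroboration); the α-branched alkyne may also erode regioselectivity. Fallback (ketone olefination instead of alkyne difunctionalisation): from alkyne 2, gold-catalysed hydration ((IPr)AuCl, AgSbF6, aqueous dioxane) would give the methyl ketone F3. Kinetic enolisation at the methyl group (LiN(iPr)2, THF, −78 °C) and aldol addition to monomeric formaldehyde would give the β-hydroxy ketone F4, and silylation (TBSCl, imidazole) the silyl ether F5. Boron-Wittig olefination with LiCH(Bpin)2 (from CH2(Bpin)2 and lithium 2,2,6,6-tetramethylpiperidide) should place boron trans to the larger α-branched substituent and rejoins the route at alkenyl boronate 4.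

3. Step 8. Metathesis at the vinyl group, which sits between two quaternary carbons, may be slow, so that catalyst decomposition and acrylate homodimerisation win. Fallback (carbonylation instead of metathesis, which also makes step 9 unnecessary): from lactone 13, linear-selective hydroformylation (Rh(acac)(CO)2, BiPhePhos, CO/H2, toluene, 60 °C) would give the aldehyde F6. Pinnick oxidation (NaClO2, NaH2PO4, 2-methyl-2-butene, t-BuOH/H2O) would give the acid F7, and esterification with Me3SiCHN2 in MeOH/toluene rejoins the route at ester 16.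

Further compounds
F1 | step 6 | 1-[(2RS,5R,6E)-6-{2-[(tert-butyldimethylsilyl)oxy]ethyl}-5-methyl-2-(prop-1-en-2-yl)nona-6,8-dienoyl]pyrrolidine | C=C(C)C(C(=O)N1CCCC1)CC[C@@H](C)/C(CCO[Si](C)(C)C(C)(C)C)=C/C=C
F2 | step 6 | 1-[(1R,2R,5S,7R)-1-{2-[(tert-butyldimethylsilyl)oxy]ethyl}-7-ethenyl-2-methyl-5-(prop-1-en-2-yl)bicyclo[3.1.1]heptan-6-ylidene]pyrrolidin-1-ium trifluoromethanesulfonate | C=C(C)[C@@]12CC[C@@H](C)[C@@](CCO[Si](C)(C)C(C)(C)C)(C1=[N+]3CCCC3)[C@H]2C=C.[O-]S(=O)(=O)C(F)(F)F
F3 | step 2 | (3R)-3,7-dimethyloct-6-en-2-one | CC(=O)[C@H](C)CCC=C(C)C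
F4 | step 2 | (4R)-1-hydroxy-4,8-dimethylnon-7-en-3-one | OCCC(=O)[C@H](C)CCC=C(C)C
F5 | step 2 | (4R)-1-[(tert-butyldimethylsilyl)oxy]-4,8-dimethylnon-7-en-3-one | CC(C)(C)[Si](C)(C)OCCC(=O)[C@H](C)CCC=C(C)C
F6 | step 8 | 3-[(1R,2R,5S,8R)-1-{2-[(tert-butyldimethylsilyl)oxy]ethyl}-2-methyl-7-oxo-5-(prop-1-en-2-yl)-6-oxabicyclo[3.2.1]octan-8-yl]propanal | C=C(C)[C@@]12CC[C@@H](C)[C@@](CCO[Si](C)(C)C(C)(C)C)(C(=O)O1)[C@H]2CCC=O
F7 | step 8 | 3-[(1R,2R,5S,8R)-1-{2-[(tert-butyldimethylsilyl)oxy]ethyl}-2-methyl-7-oxo-5-(prop-1-en-2-yl)-6-oxabicyclo[3.2.1]octan-8-yl]propanoic acid | C=C(C)[C@@]12CC[C@@H](C)[C@@](CCO[Si](C)(C)C(C)(C)C)(C(=O)O1)[C@H]2CCC(=O)O
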